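**Plan**

- Retrosynthesis: the oxirane oxygen and the three O-benzyl groups are removed first. Ring A (the 2-prenyl-4-alkylphenol) is then taken back to a cyclohex-2-enone and cut at C1–C2 and C5–C6 (C1 carries the CH2 link, C3 the prenyl group, C4 the oxygen).
- Feature used: C4–O of ring A can be a ketone carbonyl with the prenyl-bearing C3 as its α-carbon and C2 as an enone methylidene, while C6 and C1 are the carbonyl and α-carbons of an aldehyde hanging from the benzylic CH2.
- Further cuts: the bond from the quaternary C2 of ring C (the butenolide) to its CH2CH2CHO arm (acrolein), then ring C itself into 4-hydroxyphenylpyruvic acid and methyl glyoxylate.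
- Forward order: ring C with ring B attached, then the aldehyde arm, then ring A by annulation and aromatisation, then the epoxide, then debenzylation.
- Stereochemistry: the (R) quaternary carbon comes from a catalyst-controlled Michael addition; the (R) oxirane carbon from reagent-controlled Shi epoxidation; the sp3 centres made in the annulation are erased on aromatisation.

Key step: step 5

Assumption: the sense of induction of the cinchona catalyst in step 3 cannot be predicted with confidence for this butenolide; the quinidine-derived catalyst is written for the (R) series, and its quinine-derived pseudoenantiomer is to be used if the opposite sense is found.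

Step 1
Reactants: 1 4-hydroxyphenylpyruvic acid; 2 methyl glyoxylate
Product: 4 methyl 4-hydroxy-3-(4-hydroxyphenyl)-5-oxo-2,5-dihydrofuran-2-carboxylate (racemic), via aldol hydroxy acid 3 (not isolated)
Conditions: 2 (1.5 equiv), Et3N (2.5 equiv), THF, 0 °C to rt; then 2 M HCl, rt
Reagents that add atoms: none
Why: Cross-aldol addition of the benzylic enol carbon of the α-keto acid to the far more electrophilic glyoxylate aldehyde, followed by acid lactonisation of the γ-hydroxy α-keto acid and enolisation, is the standard isotetronic acid synthesis.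

Step 2
Reactants: 4 methyl 4-hydroxy-3-(4-hydroxyphenyl)-5-oxo-2,5-dihydrofuran-2-carboxylate
Product: 5 methyl 4-(benzyloxy)-3-[4-(benzyloxy)phenyl]-5-oxo-2,5-dihydrofuran-2-carboxylate (racemic)
Conditions: BnOH (2.2 equiv), PPh3 (2.2 equiv), DIAD (2.2 equiv), THF, 0 °C to rt
Reagents that add atoms: benzyl alcohol, OCc1ccccc1
Why: Mitsunobu etherification alkylates only the two acidic O–H groups (enol, then phenol) and, unlike BnBr with a carbonate base, never generates the C2 carbanion of ring C that would be C-benzylated.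

Step 3
Reactants: 5 methyl 4-(benzyloxy)-3-[4-(benzyloxy)phenyl]-5-oxo-2,5-dihydrofuran-2-carboxylate; 6 acrolein
Product: 7 methyl (2R)-4-(benzyloxy)-3-[4-(benzyloxy)phenyl]-5-oxo-2-(3-oxopropyl)-2,5-dihydrofuran-2-carboxylate
Conditions: 6 (3 equiv, freshly distilled), 9-O-(phenanthren-9-yl)cupreidine (10 mol %), CH2Cl2, −25 °C
Reagents that add atoms: none
Why: Michael addition under bifunctional cinchona catalysis: the quinuclidine nitrogen deprotonates the doubly activated C2–H of ring C to a planar 2-oxidofuran, the 6'-OH binds acrolein, and bond formation at C2 (which restores the conjugated butenolide) on the face left open in the chiral ion pair sets the quaternary (R) centre, as in the established additions of α-substituted β-keto esters and γ-substituted butenolides to enals.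

Step 4
Reactants: 8 6-methylhept-5-en-2-one
Product: 9 6-methyl-3-methylidenehept-5-en-2-one
Conditions: (CH2O)n (2 equiv), i-Pr2NH2+ CF3CO2− (1 equiv), CF3CO2H (10 mol %), THF, reflux
Reagents that add atoms: paraformaldehyde (as formaldehyde), C=O
Why: Mannich-type α-methylenation (aminomethylation through the more substituted enol, then β-elimination of the amine) places the methylidene on C3, the usual site for methyl alkyl ketones under acid catalysis; any terminal regioisomer would be removed by distillation.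

Step 5
Reactants: 7 methyl (2R)-4-(benzyloxy)-3-[4-(benzyloxy)phenyl]-5-oxo-2-(3-oxopropyl)-2,5-dihydrofuran-2-carboxylate; 9 6-methyl-3-methylidenehept-5-en-2-one
Product: 11 methyl (2R)-4-(benzyloxy)-3-[4-(benzyloxy)phenyl]-2-{[5-(3-methylbut-2-en-1-yl)-4-oxocyclohex-2-en-1-yl]methyl}-5-oxo-2,5-dihydrofuran-2-carboxylate (mixture of ring diastereomers), via keto aldehyde 10 (not isolated)
Conditions: 9 (2.5 equiv), pyrrolidine (30 mol %), AcOH (30 mol %), toluene, 0 °C to rt; then 50 °C
Reagents that add atoms: none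
Why: Pyrrolidine converts the aldehyde of 7 into an enamine whose β-carbon adds to the methylidene carbon of 9, and hydrolysis of the resulting iminium gives the 1,5-keto aldehyde 10. The methyl ketone of 10, as its less substituted enamine or enol, then attacks the aldehyde carbon and water is lost, so that the C1–C2 and C5–C6 bonds of ring A are made in one flask. The closest known reaction type is the secondary-amine-mediated Michael–aldol (Robinson-type) annulation of aldehydes with vinyl ketones to 4-substituted cyclohex-2-enones, here with an α-branched vinyl ketone. Ring A closes by a 6-(enolendo)-exo-trig aldol condensation. The two new sp3 centres (C1 and C3 of ring A) form without control and need none, because both become sp2 carbons in step 7. The step needs cross-addition to win over self-aldol of 7 and over retro-Michael loss of acrolein from the quaternary carbon, which the excess of 9, the buffered catalytic amine and the absence of a hydrogen on the quaternary carbon should secure; the regiochemistry is fixed because methyl-to-aldehyde closure is the only one that gives a six-membered ring.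

Step 6
Reactants: 11 methyl (2R)-4-(benzyloxy)-3-[4-(benzyloxy)phenyl]-2-{[5-(3-methylbut-2-en-1-yl)-4-oxocyclohex-2-en-1-yl]methyl}-5-oxo-2,5-dihydrofuran-2-carboxylate
Product: 12 methyl (2R)-4-(benzyloxy)-3-[4-(benzyloxy)phenyl]-2-{[4-(tert-butyldimethylsilyloxy)-5-(3-methylbut-2-en-1-yl)cyclohexa-2,4-dien-1-yl]methyl}-5-oxo-2,5-dihydrofuran-2-carboxylate
Conditions: TBSOTf (1.3 equiv), Et3N (2 equiv), CH2Cl2, 0 °C
Reagents that add atoms: tert-butyldimethylsilyl trifluoromethanesulfonate, CC(C)(C)[Si](C)(C)OS(=O)(=O)C(F)(F)F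
Why: Soft enolisation (O-silylation of the enone carbonyl, then deprotonation by the amine) gives the 2-silyloxy-1,3-diene; the linear dienol ether, if it also forms, leads to the same arene in step 7.

Step 7
Reactants: 12 methyl (2R)-4-(benzyloxy)-3-[4-(benzyloxy)phenyl]-2-{[4-(tert-butyldimethylsilyloxy)-5-(3-methylbut-2-en-1-yl)cyclohexa-2,4-dien-1-yl]methyl}-5-oxo-2,5-dihydrofuran-2-carboxylate
Product: 13 methyl (2R)-4-(benzyloxy)-3-[4-(benzyloxy)phenyl]-2-{[4-(tert-butyldimethylsilyloxy)-3-(3-methylbut-2-en-1-yl)phenyl]methyl}-5-oxo-2,5-dihydrofuran-2-carboxylate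
Conditions: DDQ (1.2 equiv), 2,4,6-collidine (2 equiv), benzene, rt
Reagents that add atoms: none
Why: DDQ dehydrogenation of a silyloxycyclohexadiene (hydride abstraction from a ring sp3 carbon, then proton loss) is driven by aromatisation, removes both uncontrolled ring stereocentres, and leaves the silyl group on oxygen so that no free ortho-prenyl phenol is exposed to the quinone.

Step 8
Reactants: 13 methyl (2R)-4-(benzyloxy)-3-[4-(benzyloxy)phenyl]-2-{[4-(tert-butyldimethylsilyloxy)-3-(3-methylbut-2-en-1-yl)phenyl]methyl}-5-oxo-2,5-dihydrofuran-2-carboxylate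
Product: 14 methyl (2R)-4-(benzyloxy)-2-{[4-(benzyloxy)-3-(3-methylbut-2-en-1-yl)phenyl]methyl}-3-[4-(benzyloxy)phenyl]-5-oxo-2,5-dihydrofuran-2-carboxylate
Conditions: CsF (2 equiv), BnBr (1.5 equiv), DMF, rt
Reagents that add atoms: benzyl bromide, BrCc1ccccc1
Why: Fluoride-induced desilylation gives the caesium phenoxide, which is benzylated in the same flask (Williamson ether synthesis); the molecule has no other acidic site.

Step 9
Reactants: 14 methyl (2R)-4-(benzyloxy)-2-{[4-(benzyloxy)-3-(3-methylbut-2-en-1-yl)phenyl]methyl}-3-[4-(benzyloxy)phenyl]-5-oxo-2,5-dihydrofuran-2-carboxylate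
Product: 15 methyl (2R)-4-(benzyloxy)-2-[(4-(benzyloxy)-3-{[(2R)-3,3-dimethyloxiran-2-yl]methyl}phenyl)methyl]-3-[4-(benzyloxy)phenyl]-5-oxo-2,5-dihydrofuran-2-carboxylate
Conditions: Shi ketone (1,2:4,5-di-O-isopropylidene-β-D-erythro-2,3-hexodiulo-2,6-pyranose, from D-fructose, 30 mol %), Oxone (2KHSO5·KHSO4·K2SO4), K2CO3, Bu4NHSO4 (cat.), MeCN–CH2(OMe)2–aq. Na2B4O7 buffer (pH about 10.5), 0 °C
Reagents that add atoms: Oxone (active component potassium peroxymonosulfate), [K+].[O-]S(=O)(=O)OO
Why: Shi asymmetric epoxidation: the chiral dioxirane transfers oxygen through a spiro transition state to the electron-rich trisubstituted prenyl alkene (the push–pull alkene of ring C is far less nucleophilic), and the D-fructose-derived ketone is expected to give the (R) oxirane carbon by the facial preference it shows for other trisubstituted and trans-disubstituted alkenes.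

Step 10
Reactants: 15 methyl (2R)-4-(benzyloxy)-2-[(4-(benzyloxy)-3-{[(2R)-3,3-dimethyloxiran-2-yl]methyl}phenyl)methyl]-3-[4-(benzyloxy)phenyl]-5-oxo-2,5-dihydrofuran-2-carboxylate
Product: 16 methyl (2R)-2-[(3-{[(2R)-3,3-dimethyloxiran-2-yl]methyl}-4-hydroxyphenyl)methyl]-4-hydroxy-3-(4-hydroxyphenyl)-5-oxo-2,5-dihydrofuran-2-carboxylate
Conditions: H2 (1 atm), 10 % Pd/C, EtOAc, rt, stopped at full conversion; filtration, concentration below 30 °C
Reagents that add atoms: none
Why: Catalytic hydrogenolysis cleaves the two aryl benzyl ethers and the enol benzyl ether under neutral conditions, under which the non-benzylic trialkyl oxirane and the tetrasubstituted alkene of ring C should persist, and the short contact time limits opening of the oxirane by the freed ortho phenol.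

**Compound list**

1 | 4-hydroxyphenylpyruvic acid | OC(=O)C(=O)Cc1ccc(O)cc1 | starting material
2 | methyl glyoxylate | COC(=O)C=O | starting material
3 | 4-hydroxy-3-(4-hydroxyphenyl)-5-methoxy-2,5-dioxopentanoic acid (aldol hydroxy acid, diastereomer mixture) | OC(=O)C(=O)C(c1ccc(O)cc1)C(O)C(=O)OC | intermediate
4 | methyl 4-hydroxy-3-(4-hydroxyphenyl)-5-oxo-2,5-dihydrofuran-2-carboxylate (racemic) | COC(=O)C1OC(=O)C(O)=C1c1ccc(O)cc1 | intermediate
5 | methyl 4-(benzyloxy)-3-[4-(benzyloxy)phenyl]-5-oxo-2,5-dihydrofuran-2-carboxylate (racemic) | COC(=O)C1OC(=O)C(OCc2ccccc2)=C1c1ccc(OCc2ccccc2)cc1 | intermediate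
6 | acrolein | C=CC=O | starting material
7 | methyl (2R)-4-(benzyloxy)-3-[4-(benzyloxy)phenyl]-5-oxo-2-(3-oxopropyl)-2,5-dihydrofuran-2-carboxylate | COC(=O)[C@]1(CCC=O)OC(=O)C(OCc2ccccc2)=C1c1ccc(OCc2ccccc2)cc1 | intermediate
8 | 6-methylhept-5-en-2-one | CC(=O)CCC=C(C)C | starting material
9 | 6-methyl-3-methylidenehept-5-en-2-one | CC(=O)C(=C)CC=C(C)C | intermediate
10 | methyl (2R)-2-(4-acetyl-2-formyl-7-methyloct-6-en-1-yl)-4-(benzyloxy)-3-[4-(benzyloxy)phenyl]-5-oxo-2,5-dihydrofuran-2-carboxylate (keto aldehyde, diastereomer mixture) | COC(=O)[C@]1(CC(C=O)CC(CC=C(C)C)C(C)=O)OC(=O)C(OCc2ccccc2)=C1c1ccc(OCc2ccccc2)cc1 | intermediate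
11 | methyl (2R)-4-(benzyloxy)-3-[4-(benzyloxy)phenyl]-2-{[5-(3-methylbut-2-en-1-yl)-4-oxocyclohex-2-en-1-yl]methyl}-5-oxo-2,5-dihydrofuran-2-carboxylate (ring diastereomers) | COC(=O)[C@]1(CC2C=CC(=O)C(CC=C(C)C)C2)OC(=O)C(OCc2ccccc2)=C1c1ccc(OCc2ccccc2)cc1 | intermediate
12 | methyl (2R)-4-(benzyloxy)-3-[4-(benzyloxy)phenyl]-2-{[4-(tert-butyldimethylsilyloxy)-5-(3-methylbut-2-en-1-yl)cyclohexa-2,4-dien-1-yl]methyl}-5-oxo-2,5-dihydrofuran-2-carboxylate | COC(=O)[C@]1(CC2C=CC(O[Si](C)(C)C(C)(C)C)=C(CC=C(C)C)C2)OC(=O)C(OCc2ccccc2)=C1c1ccc(OCc2ccccc2)cc1 | intermediate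
13 | methyl (2R)-4-(benzyloxy)-3-[4-(benzyloxy)phenyl]-2-{[4-(tert-butyldimethylsilyloxy)-3-(3-methylbut-2-en-1-yl)phenyl]methyl}-5-oxo-2,5-dihydrofuran-2-carboxylate | COC(=O)[C@]1(Cc2ccc(O[Si](C)(C)C(C)(C)C)c(CC=C(C)C)c2)OC(=O)C(OCc2ccccc2)=C1c1ccc(OCc2ccccc2)cc1 | intermediate
14 | methyl (2R)-4-(benzyloxy)-2-{[4-(benzyloxy)-3-(3-methylbut-2-en-1-yl)phenyl]methyl}-3-[4-(benzyloxy)phenyl]-5-oxo-2,5-dihydrofuran-2-carboxylate | COC(=O)[C@]1(Cc2ccc(OCc3ccccc3)c(CC=C(C)C)c2)OC(=O)C(OCc2ccccc2)=C1c1ccc(OCc2ccccc2)cc1 | intermediate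
15 | methyl (2R)-4-(benzyloxy)-2-[(4-(benzyloxy)-3-{[(2R)-3,3-dimethyloxiran-2-yl]methyl}phenyl)methyl]-3-[4-(benzyloxy)phenyl]-5-oxo-2,5-dihydrofuran-2-carboxylate | COC(=O)[C@]1(Cc2ccc(OCc3ccccc3)c(C[C@H]3OC3(C)C)c2)OC(=O)C(OCc2ccccc2)=C1c1ccc(OCc2ccccc2)cc1 | intermediate
16 | methyl (2R)-2-[(3-{[(2R)-3,3-dimethyloxiran-2-yl]methyl}-4-hydroxyphenyl)methyl]-4-hydroxy-3-(4-hydroxyphenyl)-5-oxo-2,5-dihydrofuran-2-carboxylate | COC(=O)[C@]1(Cc2ccc(O)c(C[C@H]3OC3(C)C)c2)OC(=O)C(O)=C1c1ccc(O)cc1 | target

**Step count**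

Total: 10 steps. Longest linear sequence: 9 steps (steps 1, 2, 3, 5, 6, 7, 8, 9, 10); step 4 is a one-step branch.

**Steps most likely to fail**

Step 3. The enantiofacial discrimination of the planar 2-oxidofuran in its ion pair with the catalyst may be poor, or polymerisation of acrolein may outpace the addition. The fallback sets out from 5: addition to acrolein with catalytic Et3N in CH2Cl2 should give the racemic methyl 4-(benzyloxy)-3-[4-(benzyloxy)phenyl]-5-oxo-2-(3-oxopropyl)-2,5-dihydrofuran-2-carboxylate F1. Preparative supercritical-fluid chromatography on a polysaccharide chiral stationary phase then separates the (2R) enantiomer, which is 7, from the (2S) enantiomer F2. The route is rejoined at 7.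

Step 5. The hindered enamine may add only slowly to the α-branched enone, so that self-aldol of the aldehyde and retro-Michael cleavage at the quaternary carbon (with loss of optical purity) compete. The fallback sets out from 7: the same pyrrolidine/AcOH annulation is run with the much more reactive but-3-en-2-one to give methyl (2R)-4-(benzyloxy)-3-[4-(benzyloxy)phenyl]-5-oxo-2-[(4-oxocyclohex-2-en-1-yl)methyl]-2,5-dihydrofuran-2-carboxylate F3. Kinetic deprotonation of its α'-CH2 with LiN(i-Pr)2 in THF at −78 °C, the only kinetically acidic site at that temperature, and alkylation with 1-bromo-3-methylbut-2-ene then place the prenyl group next to the carbonyl. The route is rejoined at 11.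

Step 10. The ortho phenol, once freed on the catalyst surface beside the acidic enol, may open the oxirane to a dihydrobenzofuran or chroman. The fallback sets out from 13 and keeps that phenol silylated until the end. Shi epoxidation of 13 under the conditions of step 9 should give methyl (2R)-4-(benzyloxy)-3-[4-(benzyloxy)phenyl]-2-[(4-(tert-butyldimethylsilyloxy)-3-{[(2R)-3,3-dimethyloxiran-2-yl]methyl}phenyl)methyl]-5-oxo-2,5-dihydrofuran-2-carboxylate F4. Hydrogenolysis (H2, Pd/C, EtOAc) of its two benzyl ethers gives methyl (2R)-2-[(4-(tert-butyldimethylsilyloxy)-3-{[(2R)-3,3-dimethyloxiran-2-yl]methyl}phenyl)methyl]-4-hydroxy-3-(4-hydroxyphenyl)-5-oxo-2,5-dihydrofuran-2-carboxylate F5. Desilylation with Bu4NF buffered with AcOH in THF at 0 °C then frees the last phenol in the absence of the metal catalyst, and the route is rejoined at 16.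

**Further compounds**

F1 | step 3 | methyl 4-(benzyloxy)-3-[4-(benzyloxy)phenyl]-5-oxo-2-(3-oxopropyl)-2,5-dihydrofuran-2-carboxylate (racemic) | COC(=O)C1(CCC=O)OC(=O)C(OCc2ccccc2)=C1c1ccc(OCc2ccccc2)cc1
F2 | step 3 | methyl (2S)-4-(benzyloxy)-3-[4-(benzyloxy)phenyl]-5-oxo-2-(3-oxopropyl)-2,5-dihydrofuran-2-carboxylate | COC(=O)[C@@]1(CCC=O)OC(=O)C(OCc2ccccc2)=C1c1ccc(OCc2ccccc2)cc1
F3 | step 5 | methyl (2R)-4-(benzyloxy)-3-[4-(benzyloxy)phenyl]-5-oxo-2-[(4-oxocyclohex-2-en-1-yl)methyl]-2,5-dihydrofuran-2-carboxylate (ring epimers) | COC(=O)[C@]1(CC2C=CC(=O)CC2)OC(=O)C(OCc2ccccc2)=C1c1ccc(OCc2ccccc2)cc1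
F4 | step 10 | methyl (2R)-4-(benzyloxy)-3-[4-(benzyloxy)phenyl]-2-[(4-(tert-butyldimethylsilyloxy)-3-{[(2R)-3,3-dimethyloxiran-2-yl]methyl}phenyl)methyl]-5-oxo-2,5-dihydrofuran-2-carboxylate | COC(=O)[C@]1(Cc2ccc(O[Si](C)(C)C(C)(C)C)c(C[C@H]3OC3(C)C)c2)OC(=O)C(OCc2ccccc2)=C1c1ccc(OCc2ccccc2)cc1
F5 | step 10 | methyl (2R)-2-[(4-(tert-butyldimethylsilyloxy)-3-{[(2R)-3,3-dimethyloxiran-2-yl]methyl}phenyl)methyl]-4-hydroxy-3-(4-hydroxyphenyl)-5-oxo-2,5-dihydrofuran-2-carboxylate | COC(=O)[C@]1(Cc2ccc(O[Si](C)(C)C(C)(C)C)c(C[C@H]3OC3(C)C)c2)OC(=O)C(O)=C1c1ccc(O)cc1
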